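**Plan**

- Retrosynthesis cuts, in this order: the C2–aryl bond of the flavanone (rings A/C from ring B), the two aryl–prenyl bonds, and the C2–C3 bond of the 2,2-dimethylchromane (rings B/D, chromane numbering O1, C2, C3, C4, C4a–C8a).
- Enabling feature: C2 of ring D is a fully substituted carbon on the aryl ether oxygen O1, and C3–C4 is a two-carbon arm on C4a, ortho to that oxygen. C2 can therefore be raised as a tertiary α-aryloxy radical by loss of CO2 from an aryloxyisobutyric acid and caught by an ortho vinyl group at its terminal carbon (the future C3).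
- Forward, ring D is closed first on a 2-bromo-4-chloro-6-vinylphenol core; the bromide at C8 is then exchanged for prenyl and the chloride at C6 for B(OH)2.
- Rings A/C come from 7-hydroxychromone by O-allylation, Claisen shift to C8, silylation and cross-metathesis to the prenyl group.
- The halves are joined by a ligand-controlled palladium-catalysed 1,4-addition that sets the only stereocentre, C2 of the flavanone, as (S); buffered desilylation ends the route.

Key step: step 3

Remark (assumption): the facial sense of the t-BuPyOx–palladium catalyst on chromones is taken to be the same as on 3-substituted cyclohexenones, so that the (R)-ligand gives (2S). If a model run shows the opposite sense, the (S)-ligand is used and nothing else changes. 3-Bromo-5-chlorosalicylaldehyde and 7-hydroxychromone are taken as commercial.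

**Route**

Step 1
Reactants: 1 3-bromo-5-chloro-2-hydroxybenzaldehyde
Product: 2 2-bromo-4-chloro-6-ethenylphenol
Conditions: Ph3PCH3Br (2.2 equiv), KOt-Bu (3.3 equiv), THF, 0 °C to rt; then 1 M HCl
Reagents that add atoms: methyltriphenylphosphonium bromide, C[P+](c1ccccc1)(c1ccccc1)c1ccccc1.[Br-]
Why: Wittig methylenation with excess ylide carries the free phenol through as its phenoxide, so the aldehyde should be converted to the vinyl group without protection.

Step 2
Reactants: 2 2-bromo-4-chloro-6-ethenylphenol
Product: 4 2-(2-bromo-4-chloro-6-ethenylphenoxy)-2-methylpropanoic acid, via acyl chloride 3 (not isolated)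
Conditions: 1,1,1-trichloro-2-methylpropan-2-ol (2 equiv), powdered NaOH (8 equiv), acetone, 0 °C to rt; then aq. HCl
Reagents that add atoms: 1,1,1-trichloro-2-methylpropan-2-ol (chloretone), CC(C)(O)C(Cl)(Cl)Cl; sodium hydroxide, [Na+].[OH-]
Why: Bargellini reaction, in which hydroxide turns the trichloromethyl carbinol into a gem-dichloroepoxide that the hindered phenoxide opens at the tertiary carbon to an acyl chloride hydrolysed in the flask, should install the O–CMe2–CO2H unit in one step while keeping dichlorocarbene, a threat to the vinyl group, low.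

Step 3
Reactants: 4 2-(2-bromo-4-chloro-6-ethenylphenoxy)-2-methylpropanoic acid
Product: 7 8-bromo-6-chloro-2,2-dimethylchromane, via tertiary aryloxyalkyl radical 5 (not isolated), via benzylic chromanyl radical 6 (not isolated)
Conditions: Ir[dF(CF3)ppy]2(dtbbpy)PF6 (1 mol %), 2,4,6-triisopropylbenzenethiol (10 mol %), K2HPO4 (0.3 equiv), DMF (0.02 M), 450 nm LEDs, 25 °C, degassed
Reagents that add atoms: none
Why: Proposed new method: the excited iridium photocatalyst oxidises the carboxylate of 4, loss of CO2 gives the tertiary α-aryloxyalkyl radical 5 at the future C2, this nucleophilic radical adds to the terminal carbon of the ortho vinyl group to form the C2–C3 bond and the benzylic radical 6 at C4, and 6 takes a hydrogen atom from the thiol, whose thiyl radical is returned to thiol by the reduced photocatalyst and the acid. The closest known reaction types are the photoredox decarboxylative Giese addition of α-oxy acids and the thiol-cocatalysed radical hydroalkylation of styrenes; their intramolecular use to close a chromane between C2 and C3 is the new element. Ring D closes in the 6-endo-trig mode, and no stereocentre is formed. The step needs 6-endo over 5-exo closure: attack of a bulky tertiary radical at the unsubstituted CH2 gives a benzylic radical and keeps the alkene conjugated with the arene in the transition state, whereas 5-exo attack at the aryl-bearing carbon must twist the vinyl group out of conjugation and ends in a primary radical. It also needs ring closure to outrun hydrogen transfer to 5, which the low loading of a hindered thiol and the high dilution should secure; the aryl bromide and chloride lie beyond the reducing power of this catalyst, and no second alkene is present at this stage.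

Step 4
Reactants: 7 8-bromo-6-chloro-2,2-dimethylchromane
Product: 10 6-chloro-2,2-dimethyl-8-(3-methylbut-2-en-1-yl)chromane, via aryllithium 8 (not isolated), via arylcopper 9 (not isolated)
Conditions: n-BuLi (1.05 equiv), THF, −78 °C; CuBr·SMe2 (1.0 equiv), −78 to −40 °C; prenyl bromide (1.5 equiv), −78 °C to rt
Reagents that add atoms: 1-bromo-3-methylbut-2-ene (prenyl bromide), CC(C)=CCBr
Why: Bromine–lithium exchange should take the C8 bromide and leave the C6 chloride, and the derived arylcopper should couple with prenyl bromide at its primary carbon (allylic substitution of an organocopper) to give the linear prenyl group.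

Step 5
Reactants: 10 6-chloro-2,2-dimethyl-8-(3-methylbut-2-en-1-yl)chromane
Product: 11 [2,2-dimethyl-8-(3-methylbut-2-en-1-yl)chroman-6-yl]boronic acid
Conditions: B2(OH)4 (3 equiv), second-generation XPhos aminobiphenyl palladacycle PdCl(XPhos)(2'-aminobiphenyl-2-yl) (2 mol %), XPhos (4 mol %), KOAc (3 equiv), EtOH, 80 °C
Reagents that add atoms: tetrahydroxydiboron, OB(O)B(O)O
Why: Miyaura-type borylation of an aryl chloride with tetrahydroxydiboron under a biarylphosphine palladium catalyst should give the boronic acid directly and leave the trisubstituted alkene untouched.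

Step 6
Reactants: 12 7-hydroxy-4H-chromen-4-one
Product: 13 7-(prop-2-en-1-yloxy)-4H-chromen-4-one
Conditions: allyl bromide (1.3 equiv), K2CO3 (1.5 equiv), acetone, reflux
Reagents that add atoms: allyl bromide, C=CCBr
Why: Williamson etherification of the acidic 7-hydroxyl group should proceed cleanly, since the chromone has no other nucleophilic site.

Step 7
Reactants: 13 7-(prop-2-en-1-yloxy)-4H-chromen-4-one
Product: 14 7-hydroxy-8-(prop-2-en-1-yl)-4H-chromen-4-one
Conditions: N,N-diethylaniline, 200 °C, sealed tube
Reagents that add atoms: none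
Why: Aromatic Claisen rearrangement of 7-allyloxy benzopyranones should go to C8 and not to C6, because the C7–C8 bond has the higher double-bond character in this ring system.

Step 8
Reactants: 14 7-hydroxy-8-(prop-2-en-1-yl)-4H-chromen-4-one
Product: 15 8-(prop-2-en-1-yl)-7-[tri(propan-2-yl)silyloxy]-4H-chromen-4-one
Conditions: TIPSCl (1.3 equiv), imidazole (2.5 equiv), DMF, rt to 40 °C
Reagents that add atoms: chlorotri(propan-2-yl)silane, CC(C)[Si](Cl)(C(C)C)C(C)C
Why: Silylation of the phenol gives a bulky silyl ether that should withstand the aqueous, weakly acidic coupling in step 10 and keeps the ortho-alkenyl phenol from attacking its own side chain under divalent palladium.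

Step 9
Reactants: 15 8-(prop-2-en-1-yl)-7-[tri(propan-2-yl)silyloxy]-4H-chromen-4-one
Product: 16 8-(3-methylbut-2-en-1-yl)-7-[tri(propan-2-yl)silyloxy]-4H-chromen-4-one
Conditions: 2-methyl-2-butene (excess), second-generation Grubbs catalyst RuCl2(=CHPh)(H2IMes)(PCy3) (3 mol %), CH2Cl2, 40 °C
Reagents that add atoms: 2-methyl-2-butene, CC=C(C)C
Why: Olefin cross-metathesis of the terminal allyl group with 2-methyl-2-butene should give the prenyl group, while the electron-poor C2=C3 bond of the chromone is not a metathesis partner.

Step 10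
Reactants: 16 8-(3-methylbut-2-en-1-yl)-7-[tri(propan-2-yl)silyloxy]-4H-chromen-4-one; 11 [2,2-dimethyl-8-(3-methylbut-2-en-1-yl)chroman-6-yl]boronic acid (2 equiv)
Product: 17 (2S)-2-[2,2-dimethyl-8-(3-methylbut-2-en-1-yl)chroman-6-yl]-8-(3-methylbut-2-en-1-yl)-7-[tri(propan-2-yl)silyloxy]-2,3-dihydro-4H-chromen-4-one
Conditions: Pd(OCOCF3)2 (5 mol %), (R)-t-BuPyOx (6 mol %), NH4PF6 (30 mol %), H2O (5 equiv), ClCH2CH2Cl, 60 °C
Reagents that add atoms: none
Why: Palladium-catalysed enantioselective conjugate addition of an arylboronic acid to a chromone should deliver the aryl group from a cationic arylpalladium species of divalent palladium to C2 on the enone face left open by the tert-butyl group of the pyridine–oxazoline ligand, which sets C2 as (S), and protonation of the palladium enolate by water releases the flavanone without ring opening.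

Step 11
Reactants: 17 (2S)-flavanone silyl ether
Product: 18 (2S)-2-[2,2-dimethyl-8-(3-methylbut-2-en-1-yl)chroman-6-yl]-7-hydroxy-8-(3-methylbut-2-en-1-yl)-2,3-dihydro-4H-chromen-4-one
Conditions: Bu4NF (1.2 equiv), AcOH (1.2 equiv), THF, 0 °C
Reagents that add atoms: none
Why: Fluoride cleavage of the aryl silyl ether buffered with acetic acid should free the phenol without the basic ring opening to the chalcone that would racemise C2 and without the acid that would cyclise the ortho-prenyl phenol.

**Compound list**

1 | 3-bromo-5-chloro-2-hydroxybenzaldehyde | O=Cc1cc(Cl)cc(Br)c1O | starting material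
2 | 2-bromo-4-chloro-6-ethenylphenol | C=Cc1cc(Cl)cc(Br)c1O | intermediate
3 | 2-(2-bromo-4-chloro-6-ethenylphenoxy)-2-methylpropanoyl chloride (not isolated) | C=Cc1cc(Cl)cc(Br)c1OC(C)(C)C(=O)Cl | intermediate
4 | 2-(2-bromo-4-chloro-6-ethenylphenoxy)-2-methylpropanoic acid | C=Cc1cc(Cl)cc(Br)c1OC(C)(C)C(=O)O | intermediate
5 | 2-(2-bromo-4-chloro-6-ethenylphenoxy)propan-2-yl radical (not isolated) | C=Cc1cc(Cl)cc(Br)c1O[C](C)C | intermediate
6 | 8-bromo-6-chloro-2,2-dimethylchroman-4-yl radical (not isolated) | CC1(C)C[CH]c2cc(Cl)cc(Br)c2O1 | intermediate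
7 | 8-bromo-6-chloro-2,2-dimethylchromane | CC1(C)CCc2cc(Cl)cc(Br)c2O1 | intermediate
8 | (6-chloro-2,2-dimethylchroman-8-yl)lithium (not isolated) | [Li]c1cc(Cl)cc2c1OC(C)(C)CC2 | intermediate
9 | (6-chloro-2,2-dimethylchroman-8-yl)copper (not isolated) | [Cu]c1cc(Cl)cc2c1OC(C)(C)CC2 | intermediate
10 | 6-chloro-2,2-dimethyl-8-(3-methylbut-2-en-1-yl)chromane | CC(C)=CCc1cc(Cl)cc2c1OC(C)(C)CC2 | intermediate
11 | [2,2-dimethyl-8-(3-methylbut-2-en-1-yl)chroman-6-yl]boronic acid | CC(C)=CCc1cc(B(O)O)cc2c1OC(C)(C)CC2 | intermediate
12 | 7-hydroxy-4H-chromen-4-one | O=c1ccoc2cc(O)ccc12 | starting material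
13 | 7-(prop-2-en-1-yloxy)-4H-chromen-4-one | O=c1ccoc2cc(OCC=C)ccc12 | intermediate
14 | 7-hydroxy-8-(prop-2-en-1-yl)-4H-chromen-4-one | O=c1ccoc2c(CC=C)c(O)ccc12 | intermediate
15 | 8-(prop-2-en-1-yl)-7-[tri(propan-2-yl)silyloxy]-4H-chromen-4-one | O=c1ccoc2c(CC=C)c(O[Si](C(C)C)(C(C)C)C(C)C)ccc12 | intermediate
16 | 8-(3-methylbut-2-en-1-yl)-7-[tri(propan-2-yl)silyloxy]-4H-chromen-4-one | O=c1ccoc2c(CC=C(C)C)c(O[Si](C(C)C)(C(C)C)C(C)C)ccc12 | intermediate
17 | (2S)-2-[2,2-dimethyl-8-(3-methylbut-2-en-1-yl)chroman-6-yl]-8-(3-methylbut-2-en-1-yl)-7-[tri(propan-2-yl)silyloxy]-2,3-dihydro-4H-chromen-4-one | CC(C)=CCc1cc([C@@H]2CC(=O)c3ccc(O[Si](C(C)C)(C(C)C)C(C)C)c(CC=C(C)C)c3O2)cc2c1OC(C)(C)CC2 | intermediate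
18 | (2S)-2-[2,2-dimethyl-8-(3-methylbut-2-en-1-yl)chroman-6-yl]-7-hydroxy-8-(3-methylbut-2-en-1-yl)-2,3-dihydro-4H-chromen-4-one | CC(C)=CCc1cc([C@@H]2CC(=O)c3ccc(O)c(CC=C(C)C)c3O2)cc2c1OC(C)(C)CC2 | target

**Totals and risks**

Total step count: 11. Longest linear sequence: 7 steps (steps 1 to 5, 10 and 11); the second branch (steps 6 to 9) has 4 steps.

Steps most likely to fail:

Step 3 (bears the label). What may go wrong: ring closure in the 5-exo mode at the aryl-bearing vinyl carbon, or hydrogen transfer to the tertiary radical before it cyclises (plain hydrodecarboxylation). The fallback forms the same C2–C3 bond by a known internal redox reaction; it sets out from compound 1 and comes back at compound 7.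
- Compound 1 is O-alkylated (2-iodopropane, K2CO3, DMF, 60 °C) to 3-bromo-5-chloro-2-(propan-2-yloxy)benzaldehyde F1.
- Knoevenagel condensation with Meldrum's acid (pyrrolidinium acetate cat., toluene, rt) gives 5-[3-bromo-5-chloro-2-(propan-2-yloxy)benzylidene]-2,2-dimethyl-1,3-dioxane-4,6-dione F2.
- With Sc(OTf)3 (10 mol %) in ClCH2CH2Cl at 80 °C the isopropyl methine hydrogen should shift as hydride to the benzylic carbon (1,5-hydride shift). The stabilised carbanion then closes onto the aryl oxocarbenium carbon to give 8-bromo-6-chloro-2,2,2',2'-tetramethylspiro[chromane-3,5'-[1,3]dioxane]-4',6'-dione F3.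
- Aqueous pyridine at reflux opens the dioxanedione and removes one carboxyl group, giving racemic 8-bromo-6-chloro-2,2-dimethylchromane-3-carboxylic acid F4.
- Photoredox hydrodecarboxylation (9-mesityl-10-phenylacridinium tetrafluoroborate, PhSSPh, i-Pr2NEt, CF3CH2OH, 450 nm) returns compound 7.

Step 10. What may go wrong: insufficient facial selectivity with the electron-rich arylboronic acid, protodeboronation, or insertion of the arylpalladium species into a prenyl double bond. The fallback replaces asymmetric addition by resolution; it sets out from compounds 16 and 11 and comes back at compound 17.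
- The same addition with the achiral ligand 2,2'-bipyridine (Pd(OCOCF3)2, NH4PF6, H2O, ClCH2CH2Cl, 60 °C) gives racemic 2-[2,2-dimethyl-8-(3-methylbut-2-en-1-yl)chroman-6-yl]-8-(3-methylbut-2-en-1-yl)-7-[tri(propan-2-yl)silyloxy]-2,3-dihydro-4H-chromen-4-one F5.
- Noyori asymmetric transfer hydrogenation with RuCl[(R,R)-TsDPEN](p-cymene) in HCO2H/Et3N (5:2 azeotrope), EtOAc, rt, is stopped near half conversion as a kinetic resolution. The (2R) enantiomer, for which catalyst and substrate preference coincide, should be reduced to the 2,4-cis alcohol (2R,4R)-2-[2,2-dimethyl-8-(3-methylbut-2-en-1-yl)chroman-6-yl]-8-(3-methylbut-2-en-1-yl)-7-[tri(propan-2-yl)silyloxy]chroman-4-ol F6.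
- The unreduced (2S) ketone, compound 17, is separated by chromatography.

Step 4. What may go wrong: attack at the tertiary end of the prenyl electrophile (allylic transposition), or alkylation of the aryllithium by the butyl bromide formed in the exchange. The fallback replaces organometallic alkylation by cross-coupling and metathesis; it sets out from compound 7 and comes back at compound 10.
- Stille coupling of the C8 bromide with allyltributylstannane (Pd(PPh3)4, toluene, 100 °C, chloride untouched) gives 6-chloro-2,2-dimethyl-8-(prop-2-en-1-yl)chromane F7.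
- Cross-metathesis with 2-methyl-2-butene (second-generation Grubbs catalyst, CH2Cl2, 40 °C) gives compound 10.

**Further compounds**

F1 | step 3 | 3-bromo-5-chloro-2-(propan-2-yloxy)benzaldehyde | CC(C)Oc1c(Br)cc(Cl)cc1C=O
F2 | step 3 | 5-[3-bromo-5-chloro-2-(propan-2-yloxy)benzylidene]-2,2-dimethyl-1,3-dioxane-4,6-dione | CC(C)Oc1c(Br)cc(Cl)cc1C=C1C(=O)OC(C)(C)OC1=O
F3 | step 3 | 8-bromo-6-chloro-2,2,2',2'-tetramethylspiro[chromane-3,5'-[1,3]dioxane]-4',6'-dione | CC1(C)Oc2c(Br)cc(Cl)cc2CC12C(=O)OC(C)(C)OC2=O
F4 | step 3 | 8-bromo-6-chloro-2,2-dimethylchromane-3-carboxylic acid (racemic) | CC1(C)Oc2c(Br)cc(Cl)cc2CC1C(=O)O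
F5 | step 10 | racemic 2-[2,2-dimethyl-8-(3-methylbut-2-en-1-yl)chroman-6-yl]-8-(3-methylbut-2-en-1-yl)-7-[tri(propan-2-yl)silyloxy]-2,3-dihydro-4H-chromen-4-one | CC(C)=CCc1cc(C2CC(=O)c3ccc(O[Si](C(C)C)(C(C)C)C(C)C)c(CC=C(C)C)c3O2)cc2c1OC(C)(C)CC2
F6 | step 10 | (2R,4R)-2-[2,2-dimethyl-8-(3-methylbut-2-en-1-yl)chroman-6-yl]-8-(3-methylbut-2-en-1-yl)-7-[tri(propan-2-yl)silyloxy]chroman-4-ol | CC(C)=CCc1cc([C@H]2C[C@@H](O)c3ccc(O[Si](C(C)C)(C(C)C)C(C)C)c(CC=C(C)C)c3O2)cc2c1OC(C)(C)CC2
F7 | step 4 | 6-chloro-2,2-dimethyl-8-(prop-2-en-1-yl)chromane | C=CCc1cc(Cl)cc2c1OC(C)(C)CC2
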